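Ring A carries para oxygens on C5 and C8 next to the enol-ether edge C4a–C8a–O1 of the pyran ring (chromene numbering). That pattern is the product signature of a Dötz benzannulation, so ring A is disconnected at C8–C7, C6–C5 and C5–C4a into a dihydropyranyl(methoxy)carbene complex of Cr(CO)5, one of its CO ligands and 3,3-diethoxyprop-1-yne. One operation then builds the whole arene with both oxygens and the C6 formyl carbon in place. The carbene precursor comes from (S)-linalool, whose carbinol carbon becomes C2, and already carries the finished (E)-4-hydroxy-4-methylpent-2-enyl side chain as a silyl ether, so that only arene-centred steps follow the annulation.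

Key step: step 10

Remark: no bond to the linalool carbinol carbon is made or broken anywhere; its CIP label changes between R and S along the route only because substituent priorities change (S in 1 and in the 2H-chromenes 24 to 30).

Step 1
Reactants: 1 (S)-linalool
Product: 2 (S)-3,7-dimethyloct-6-ene-1,3-diol
Conditions: 9-BBN (2.2 equiv), THF, 0 °C to rt; then NaOH, H2O2, 0 °C to rt
Reagents that add atoms: hydrogen peroxide, OO
Why: Brown hydroboration–oxidation with the bulky 9-BBN should add anti-Markovnikov to the monosubstituted vinyl group only, leaving the trisubstituted alkene and the carbinol stereocentre untouched.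

Step 2
Reactants: 2 (S)-3,7-dimethyloct-6-ene-1,3-diol
Product: 4 (S)-3,7-dimethyl-3-(trimethylsilyloxy)oct-6-en-1-yl 4-methylbenzenesulfonate, via hydroxy tosylate 3 (not isolated)
Conditions: TsCl (1.1 equiv), pyridine, CH2Cl2, 0 °C; then Me3SiCl, imidazole, 0 °C to rt
Reagents that add atoms: 4-methylbenzenesulfonyl chloride, Cc1ccc(cc1)S(=O)(=O)Cl; chlorotrimethylsilane, C[Si](C)(C)Cl
Why: Sulfonylation is selective for the primary hydroxyl, and silylating the tertiary hydroxyl in the same flask removes the alkoxide that could otherwise close an oxetane onto the tosylate under the strongly basic alkylation that follows.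

Step 3
Reactants: 4 (S)-3,7-dimethyl-3-(trimethylsilyloxy)oct-6-en-1-yl 4-methylbenzenesulfonate; 5 acetonitrile
Product: 7 (R)-5,9-dimethyl-5-(trimethylsilyloxy)dec-8-enenitrile, via lithioacetonitrile 6 (not isolated)
Conditions: 5 (3 equiv), n-BuLi, THF, −78 °C; then 4, −78 to 0 °C
Reagents that add atoms: none
Why: SN2 alkylation of the cyanomethyl anion by the unhindered primary tosylate adds the two carbons that become C4a and C8a, an excess of the anion suppressing double alkylation.

Step 4
Reactants: 7 (R)-5,9-dimethyl-5-(trimethylsilyloxy)dec-8-enenitrile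
Product: 9 (6R)-6-methyl-6-(4-methylpent-3-en-1-yl)oxan-2-ol (both anomers), via hydroxy aldehyde 8 (not isolated)
Conditions: iBu2AlH (1.3 equiv), CH2Cl2, −78 °C; then 1 M HCl, THF, 0 °C to rt
Reagents that add atoms: water, O
Why: Partial reduction of the nitrile with iBu2AlH stops at the aldehyde oxidation level, and the aqueous acid work-up releases the aldehyde, cleaves the tertiary trimethylsilyl ether and lets the 5-hydroxy aldehyde close to the six-membered lactol.

Step 5
Reactants: 9 (6R)-6-methyl-6-(4-methylpent-3-en-1-yl)oxan-2-ol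
Product: 10 (2R)-6-methoxy-2-methyl-2-(4-methylpent-3-en-1-yl)oxane (both anomers)
Conditions: MeOH, pyridinium 4-methylbenzenesulfonate (cat.), rt
Reagents that add atoms: methanol, CO
Why: Acid-catalysed acetalisation of the Fischer glycosidation type locks the lactol as a methyl acetal that is stable to base, hydride and peroxide, so that neither a free hydroxyl nor an aldehyde is present during the side-chain oxidation.

Step 6
Reactants: 10 (2R)-6-methoxy-2-methyl-2-(4-methylpent-3-en-1-yl)oxane
Product: 11 (2R)-2-[2-(3,3-dimethyloxiran-2-yl)ethyl]-6-methoxy-2-methyloxane (mixture of diastereomers)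
Conditions: mCPBA (1.1 equiv), NaHCO3, CH2Cl2, 0 °C
Reagents that add atoms: 3-chloroperoxybenzoic acid, OOC(=O)c1cccc(Cl)c1
Why: Prilezhaev epoxidation of the only alkene under buffered conditions; the new epoxide stereocentre is not controlled and need not be, because the next step erases it.

Step 7
Reactants: 11 (2R)-2-[2-(3,3-dimethyloxiran-2-yl)ethyl]-6-methoxy-2-methyloxane
Product: 14 (E)-5-[(2R)-6-methoxy-2-methyloxan-2-yl]-2-methylpent-3-en-2-ol, via hydroxy selenide 12 (not isolated), via selenoxide 13 (not isolated)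
Conditions: PhSeSePh (0.6 equiv), NaBH4, EtOH, rt to 60 °C; then H2O2 (30%), pyridine, THF, 0 °C to rt
Reagents that add atoms: none
Why: Sharpless-type epoxide-to-allylic-alcohol transposition, in which the selenolate opens the epoxide at its secondary carbon and syn elimination of the selenoxide can only run toward the chain methylene (the carbinol carbon has no hydrogen), which should give the E alkene beside the tertiary alcohol.

Step 8
Reactants: 14 (E)-5-[(2R)-6-methoxy-2-methyloxan-2-yl]-2-methylpent-3-en-2-ol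
Product: 15 (2R)-2-methyl-2-[(E)-4-methyl-4-(trimethylsilyloxy)pent-2-en-1-yl]-3,4-dihydro-2H-pyran
Conditions: Me3SiOSO2CF3 (2.5 equiv), iPr2NEt (3 equiv), CH2Cl2, −20 °C to rt
Reagents that add atoms: trimethylsilyl trifluoromethanesulfonate, C[Si](C)(C)OS(=O)(=O)C(F)(F)F
Why: Gassman-type conversion of an acetal into an enol ether, in which the silyl triflate ionises the exocyclic methoxy group and the amine removes the neighbouring ring proton of the cyclic oxocarbenium ion, while the same reagent pair silylates the tertiary allylic hydroxyl so that the organolithium step meets no acidic proton.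

Step 9
Reactants: 15 (2R)-2-methyl-2-[(E)-4-methyl-4-(trimethylsilyloxy)pent-2-en-1-yl]-3,4-dihydro-2H-pyran; 16 hexacarbonylchromium
Product: 19 pentacarbonyl{methoxy[(2R)-2-methyl-2-[(E)-4-methyl-4-(trimethylsilyloxy)pent-2-en-1-yl]-3,4-dihydro-2H-pyran-6-yl]methylidene}chromium, via 6-lithiodihydropyran 17 (not isolated), via Li[(CO)5CrC(O)R] acylate 18 (not isolated)
Conditions: t-BuLi (1.2 equiv), THF, −78 to 0 °C; Cr(CO)6, Et2O, 0 °C to rt; then MeOSO2CF3, CH2Cl2, 0 °C
Reagents that add atoms: methyl trifluoromethanesulfonate, COS(=O)(=O)C(F)(F)F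
Why: Fischer carbene synthesis, in which the enol ether is lithiated at its oxygen-bearing vinyl carbon, the alkenyllithium adds to a CO ligand of zerovalent chromium and O-methylation of the acylmetalate gives the alkenyl(methoxy)carbene complex.

Step 10
Reactants: 19 the carbene complex of step 9; 20 3,3-diethoxyprop-1-yne
Product: 22 (2R)-6-(diethoxymethyl)-8-methoxy-2-methyl-2-[(E)-4-methyl-4-(trimethylsilyloxy)pent-2-en-1-yl]chroman-5-ol, via (arene)Cr(CO)3 complex 21 (not isolated)
Conditions: 20 (2 equiv), THF (0.05 M), 50 °C, Ar; then air, Et2O, rt; filtration through Et3N-deactivated silica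
Reagents that add atoms: none
Why: This is a Dötz benzannulation of an alkenyl(alkoxy)carbene complex of zerovalent chromium with a terminal alkyne, the standard route to 4-methoxyphenols. Thermal loss of one CO frees a coordination site, the alkyne inserts into the Cr=C bond with its CH terminus joining the carbene carbon (C8–C7), and a CO ligand then inserts to give a chromium-bound dienylketene (C6–C5). Ring A closes by 6π electrocyclisation of that ketene onto the β-carbon of the dihydropyran enol ether (C5–C4a), and enolisation of the cyclohexadienone gives the phenol as its Cr(CO)3 complex 21, which air demetalates. No stereocentre is created, and C2 is remote from every reacting atom and cannot epimerise. The only selectivity needed is the alkyne orientation that places the acetal carbon on C6 beside the new hydroxyl, and the steric preference of a terminal alkyne to insert with its substituent away from the carbene carbon secures it, while an alkenyl rather than aryl carbene ligand favours the phenol over cyclopentannulated products. The C8 methoxy oxygen thus comes from the carbene carbon, the C5 hydroxyl from CO and O1 from the enol ether, with the silyl ether, the E alkene and the acetal as spectators.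

Step 11
Reactants: 22 (2R)-6-(diethoxymethyl)-8-methoxy-2-methyl-2-[(E)-4-methyl-4-(trimethylsilyloxy)pent-2-en-1-yl]chroman-5-ol
Product: 23 (2R)-5-hydroxy-2-[(E)-4-hydroxy-4-methylpent-2-en-1-yl]-8-methoxy-2-methylchroman-6-carbaldehyde
Conditions: AcOH–THF–H2O (3:1:1), rt
Reagents that add atoms: water, O
Why: Mild acid hydrolysis should take the very labile ortho-hydroxyaryl acetal to the hydrogen-bonded salicylaldehyde and cleave the tertiary trimethylsilyl ether under conditions too weak to ionise the tertiary allylic alcohol.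

Step 12
Reactants: 23 (2R)-5-hydroxy-2-[(E)-4-hydroxy-4-methylpent-2-en-1-yl]-8-methoxy-2-methylchroman-6-carbaldehyde
Product: 24 (2S)-5-hydroxy-2-[(E)-4-hydroxy-4-methylpent-2-en-1-yl]-8-methoxy-2-methyl-2H-chromene-6-carbaldehyde
Conditions: DDQ (2,3-dichloro-5,6-dicyano-1,4-benzoquinone, 1.2 equiv), 1,4-dioxane, 70 °C
Reagents that add atoms: none
Why: DDQ dehydrogenation of a 5-hydroxychroman, in which hydride loss from C4 (assisted by the ortho phenol and O1) gives an ortho-quinone methide that tautomerises to the 2H-chromene; C4 is the only benzylic CH2 next to the phenol, and the C8 methyl ether blocks oxidation to a quinone.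

Step 13
Reactants: 24 (2S)-5-hydroxy-2-[(E)-4-hydroxy-4-methylpent-2-en-1-yl]-8-methoxy-2-methyl-2H-chromene-6-carbaldehyde; 25 (E)-β-bromostyrene
Product: 27 (2S)-6-[(E)-1-hydroxy-3-phenylprop-2-en-1-yl]-2-[(E)-4-hydroxy-4-methylpent-2-en-1-yl]-8-methoxy-2-methyl-2H-chromen-5-ol (both carbinol epimers), via (E)-styryllithium 26 (not isolated)
Conditions: 25 (3.5 equiv), t-BuLi (7 equiv), Et2O, −78 °C; then 24, THF, −78 to −20 °C; pH 7 buffer; crude product used directly
Reagents that add atoms: none
Why: Bromine–lithium exchange with t-BuLi at low temperature keeps the E geometry, two equivalents of the alkenyllithium are spent on the phenol and the tertiary alcohol and a third adds 1,2 to the aldehyde; the new carbinol centre is left uncontrolled because the next step oxidises it.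

Step 14
Reactants: 27 the allylic alcohol of step 13
Product: 28 (E)-1-[(2S)-5-hydroxy-2-[(E)-4-hydroxy-4-methylpent-2-en-1-yl]-8-methoxy-2-methyl-2H-chromen-6-yl]-3-phenylprop-2-en-1-one
Conditions: MnO2 (activated, 20 equiv), CH2Cl2, rt
Reagents that add atoms: none
Why: Activated MnO2 should oxidise the benzylic and allylic secondary alcohol to the chalcone ketone and leave the tertiary allylic alcohol, which has no carbinol hydrogen, untouched.

Step 15
Reactants: 28 the methoxy chalcone of step 14
Product: 30 (E)-1-[(2S)-5,8-dihydroxy-2-[(E)-4-hydroxy-4-methylpent-2-en-1-yl]-2-methyl-2H-chromen-6-yl]-3-phenylprop-2-en-1-one (CNP0327890.1), via chromene quinone 29 (not isolated)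
Conditions: (NH4)2Ce(NO3)6 (2.2 equiv), MeCN–H2O (4:1), 0 °C; then EtOAc, aq. Na2S2O4 (excess), rt, Ar
Reagents that add atoms: water, O
Why: Oxidative demethylation of the para-methoxyphenol by tetravalent cerium gives the 2H-chromene-5,8-dione (water supplies the new C8 oxygen as methanol leaves), and Na2S2O4 reduces the acylquinone at once to the hydroquinone, so that C8–OCH3 becomes C8–OH without any acidic or nucleophilic ether cleavage.

Compound list
1 | (S)-linalool | CC(C)=CCC[C@@](O)(C)C=C | starting material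
2 | (S)-3,7-dimethyloct-6-ene-1,3-diol | CC(C)=CCC[C@@](O)(C)CCO | intermediate
3 | (S)-3-hydroxy-3,7-dimethyloct-6-en-1-yl 4-methylbenzenesulfonate | CC(C)=CCC[C@@](O)(C)CCOS(=O)(=O)c1ccc(C)cc1 | intermediate
4 | (S)-3,7-dimethyl-3-(trimethylsilyloxy)oct-6-en-1-yl 4-methylbenzenesulfonate | CC(C)=CCC[C@@](O[Si](C)(C)C)(C)CCOS(=O)(=O)c1ccc(C)cc1 | intermediate
5 | acetonitrile | CC#N | starting material
6 | lithioacetonitrile, LiCH2CN | [Li]CC#N | intermediate
7 | (R)-5,9-dimethyl-5-(trimethylsilyloxy)dec-8-enenitrile | CC(C)=CCC[C@@](O[Si](C)(C)C)(C)CCCC#N | intermediate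
8 | (R)-5-hydroxy-5,9-dimethyldec-8-enal | CC(C)=CCC[C@@](O)(C)CCCC=O | intermediate
9 | (6R)-6-methyl-6-(4-methylpent-3-en-1-yl)oxan-2-ol | CC(C)=CCC[C@@]1(C)CCCC(O)O1 | intermediate
10 | (2R)-6-methoxy-2-methyl-2-(4-methylpent-3-en-1-yl)oxane | CC(C)=CCC[C@@]1(C)CCCC(OC)O1 | intermediate
11 | (2R)-2-[2-(3,3-dimethyloxiran-2-yl)ethyl]-6-methoxy-2-methyloxane | CC1(C)OC1CC[C@@]2(C)CCCC(OC)O2 | intermediate
12 | 5-[(2R)-6-methoxy-2-methyloxan-2-yl]-2-methyl-3-(phenylselanyl)pentan-2-ol | CC(C)(O)C([Se]c1ccccc1)CC[C@@]2(C)CCCC(OC)O2 | intermediate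
13 | 5-[(2R)-6-methoxy-2-methyloxan-2-yl]-2-methyl-3-(phenylseleninyl)pentan-2-ol | CC(C)(O)C([Se](=O)c1ccccc1)CC[C@@]2(C)CCCC(OC)O2 | intermediate
14 | (E)-5-[(2R)-6-methoxy-2-methyloxan-2-yl]-2-methylpent-3-en-2-ol | CC(C)(O)/C=C/C[C@@]1(C)CCCC(OC)O1 | intermediate
15 | (2R)-2-methyl-2-[(E)-4-methyl-4-(trimethylsilyloxy)pent-2-en-1-yl]-3,4-dihydro-2H-pyran | CC(C)(O[Si](C)(C)C)/C=C/C[C@@]1(C)CCC=CO1 | intermediate
16 | hexacarbonylchromium, Cr(CO)6 (zerovalent chromium) | O=C=[Cr](=C=O)(=C=O)(=C=O)(=C=O)=C=O | starting material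
17 | [(6R)-6-methyl-6-[(E)-4-methyl-4-(trimethylsilyloxy)pent-2-en-1-yl]-5,6-dihydro-4H-pyran-2-yl]lithium | CC(C)(O[Si](C)(C)C)/C=C/C[C@@]1(C)CCC=C([Li])O1 | intermediate
18 | lithium pentacarbonyl{[(2R)-2-methyl-2-[(E)-4-methyl-4-(trimethylsilyloxy)pent-2-en-1-yl]-3,4-dihydro-2H-pyran-6-yl]carbonyl}chromate | CC(C)(O[Si](C)(C)C)/C=C/C[C@@]1(C)CCC=C(O1)C([O-])=[Cr](=C=O)(=C=O)(=C=O)(=C=O)=C=O.[Li+] | intermediate
19 | pentacarbonyl{methoxy[(2R)-2-methyl-2-[(E)-4-methyl-4-(trimethylsilyloxy)pent-2-en-1-yl]-3,4-dihydro-2H-pyran-6-yl]methylidene}chromium (zerovalent chromium) | CC(C)(O[Si](C)(C)C)/C=C/C[C@@]1(C)CCC=C(O1)C(OC)=[Cr](=C=O)(=C=O)(=C=O)(=C=O)=C=O | intermediate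
20 | 3,3-diethoxyprop-1-yne | C#CC(OCC)OCC | starting material
21 | tricarbonyl(η6-arene)chromium complex of 22, drawn as arene and Cr(CO)3 fragment joined by a dot | CC(C)(O[Si](C)(C)C)/C=C/C[C@@]1(C)CCc2c(O)c(C(OCC)OCC)cc(OC)c2O1.O=C=[Cr](=C=O)=C=O | intermediate
22 | (2R)-6-(diethoxymethyl)-8-methoxy-2-methyl-2-[(E)-4-methyl-4-(trimethylsilyloxy)pent-2-en-1-yl]chroman-5-ol | CC(C)(O[Si](C)(C)C)/C=C/C[C@@]1(C)CCc2c(O)c(C(OCC)OCC)cc(OC)c2O1 | intermediate
23 | (2R)-5-hydroxy-2-[(E)-4-hydroxy-4-methylpent-2-en-1-yl]-8-methoxy-2-methylchroman-6-carbaldehyde | CC(C)(O)/C=C/C[C@@]1(C)CCc2c(O)c(C=O)cc(OC)c2O1 | intermediate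
24 | (2S)-5-hydroxy-2-[(E)-4-hydroxy-4-methylpent-2-en-1-yl]-8-methoxy-2-methyl-2H-chromene-6-carbaldehyde | CC(C)(O)/C=C/C[C@@]1(C)C=Cc2c(O)c(C=O)cc(OC)c2O1 | intermediate
25 | (E)-β-bromostyrene | Br/C=C/c1ccccc1 | starting material
26 | (E)-(2-phenylethenyl)lithium | [Li]/C=C/c1ccccc1 | intermediate
27 | (2S)-6-[(E)-1-hydroxy-3-phenylprop-2-en-1-yl]-2-[(E)-4-hydroxy-4-methylpent-2-en-1-yl]-8-methoxy-2-methyl-2H-chromen-5-ol | CC(C)(O)/C=C/C[C@@]1(C)C=Cc2c(O)c(C(O)/C=C/c3ccccc3)cc(OC)c2O1 | intermediate
28 | (E)-1-[(2S)-5-hydroxy-2-[(E)-4-hydroxy-4-methylpent-2-en-1-yl]-8-methoxy-2-methyl-2H-chromen-6-yl]-3-phenylprop-2-en-1-one | CC(C)(O)/C=C/C[C@@]1(C)C=Cc2c(O)c(C(=O)/C=C/c3ccccc3)cc(OC)c2O1 | intermediate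
29 | (2S)-2-[(E)-4-hydroxy-4-methylpent-2-en-1-yl]-2-methyl-6-[(E)-3-phenylprop-2-enoyl]-2H-chromene-5,8-dione | CC(C)(O)/C=C/C[C@@]1(C)C=CC2=C(O1)C(=O)C=C(C(=O)/C=C/c3ccccc3)C2=O | intermediate
30 | (E)-1-[(2S)-5,8-dihydroxy-2-[(E)-4-hydroxy-4-methylpent-2-en-1-yl]-2-methyl-2H-chromen-6-yl]-3-phenylprop-2-en-1-one (CNP0327890.1) | CC(C)(O)/C=C/C[C@@]1(C)C=Cc2c(O)c(C(=O)/C=C/c3ccccc3)cc(O)c2O1 | target

Total step count: 15.
Longest linear sequence: 15 steps, from (S)-linalool 1 to 30.

Steps most likely to fail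

Step 10. The two acetal oxygens of the alkyne may chelate chromium after insertion and divert the vinylcarbene from CO insertion toward non-aromatic or doubly inserted products, and the ortho-hydroxyaryl acetal may be lost or over-oxidised during oxidative demetalation. The fallback changes how the C6 formyl group is reached: the carbon is carried through the annulation as a robust silyl-protected hydroxymethyl group and oxidised afterwards. It sets out from 19. Benzannulation with commercial tert-butyldimethyl(prop-2-yn-1-yloxy)silane under the thermal conditions of step 10 should give (2R)-6-[(tert-butyldimethylsilyloxy)methyl]-8-methoxy-2-methyl-2-[(E)-4-methyl-4-(trimethylsilyloxy)pent-2-en-1-yl]chroman-5-ol F1. Bu4NF in THF should remove both silyl groups to give (2R)-6-(hydroxymethyl)-2-[(E)-4-hydroxy-4-methylpent-2-en-1-yl]-8-methoxy-2-methylchroman-5-ol F2. Activated MnO2 in CH2Cl2 should then oxidise the ortho-hydroxybenzylic alcohol to the salicylaldehyde, which brings the route back at 23.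

Step 8. The silyl triflate may ionise the endocyclic C–O bond, opening the ring to an acyclic enol ether, or ionise the tertiary allylic silyl ether, instead of expelling methoxide. The fallback replaces Lewis-acid ionisation of the acetal by sulfonate elimination from the lactol. It sets out from 14. AcOH–THF–H2O should hydrolyse the methyl acetal to (6R)-6-[(E)-4-hydroxy-4-methylpent-2-en-1-yl]-6-methyloxan-2-ol F3. MsCl (1.2 equiv) and Et3N in THF, −20 to 60 °C, should sulfonylate the hemiacetal hydroxyl much faster than the tertiary one and eliminate to (E)-2-methyl-5-[(2R)-2-methyl-3,4-dihydro-2H-pyran-2-yl]pent-3-en-2-ol F4. Me3SiCl and imidazole then silylate the tertiary alcohol, which brings the route back at 15.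

Step 12. Hydride abstraction may be overtaken by further oxidation of the electron-rich phenol, or the acidic hydroquinone by-product may ionise the tertiary allylic alcohol at the reaction temperature. The fallback introduces the C3–C4 alkene at the end in a redox-neutral way instead. It sets out from 23. Addition of 26 as in step 13 should give (2R)-6-[(E)-1-hydroxy-3-phenylprop-2-en-1-yl]-2-[(E)-4-hydroxy-4-methylpent-2-en-1-yl]-8-methoxy-2-methylchroman-5-ol F5. MnO2 should give (E)-1-[(2R)-5-hydroxy-2-[(E)-4-hydroxy-4-methylpent-2-en-1-yl]-8-methoxy-2-methylchroman-6-yl]-3-phenylprop-2-en-1-one F6. (NH4)2Ce(NO3)6 in MeCN–H2O should give (2R)-2-[(E)-4-hydroxy-4-methylpent-2-en-1-yl]-2-methyl-6-[(E)-3-phenylprop-2-enoyl]-3,4-dihydro-2H-chromene-5,8-dione F7. Et3N in CH2Cl2 under Ar should then tautomerise the acylquinone through its ortho-quinone methide (proton loss from C4, then from C3) to the chromene hydroquinone, which brings the route back at 30.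

Further compounds
F1 | step 10 | (2R)-6-[(tert-butyldimethylsilyloxy)methyl]-8-methoxy-2-methyl-2-[(E)-4-methyl-4-(trimethylsilyloxy)pent-2-en-1-yl]chroman-5-ol | CC(C)(O[Si](C)(C)C)/C=C/C[C@@]1(C)CCc2c(O)c(CO[Si](C)(C)C(C)(C)C)cc(OC)c2O1
F2 | step 10 | (2R)-6-(hydroxymethyl)-2-[(E)-4-hydroxy-4-methylpent-2-en-1-yl]-8-methoxy-2-methylchroman-5-ol | CC(C)(O)/C=C/C[C@@]1(C)CCc2c(O)c(CO)cc(OC)c2O1
F3 | step 8 | (6R)-6-[(E)-4-hydroxy-4-methylpent-2-en-1-yl]-6-methyloxan-2-ol | CC(C)(O)/C=C/C[C@@]1(C)CCCC(O)O1
F4 | step 8 | (E)-2-methyl-5-[(2R)-2-methyl-3,4-dihydro-2H-pyran-2-yl]pent-3-en-2-ol | CC(C)(O)/C=C/C[C@@]1(C)CCC=CO1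
F5 | step 12 | (2R)-6-[(E)-1-hydroxy-3-phenylprop-2-en-1-yl]-2-[(E)-4-hydroxy-4-methylpent-2-en-1-yl]-8-methoxy-2-methylchroman-5-ol | CC(C)(O)/C=C/C[C@@]1(C)CCc2c(O)c(C(O)/C=C/c3ccccc3)cc(OC)c2O1
F6 | step 12 | (E)-1-[(2R)-5-hydroxy-2-[(E)-4-hydroxy-4-methylpent-2-en-1-yl]-8-methoxy-2-methylchroman-6-yl]-3-phenylprop-2-en-1-one | CC(C)(O)/C=C/C[C@@]1(C)CCc2c(O)c(C(=O)/C=C/c3ccccc3)cc(OC)c2O1
F7 | step 12 | (2R)-2-[(E)-4-hydroxy-4-methylpent-2-en-1-yl]-2-methyl-6-[(E)-3-phenylprop-2-enoyl]-3,4-dihydro-2H-chromene-5,8-dione | CC(C)(O)/C=C/C[C@@]1(C)CCC2=C(O1)C(=O)C=C(C(=O)/C=C/c3ccccc3)C2=O
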